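Subtract before you integrate; here are the flasks you asked about, with what you want from them.

| flask | first end groups | second end groups | protic impurity | time |
|---|---|---|---|---|
| Friday's | 0.010 M | 0.00600 M | 3.00 mM | 20 d |
| Wednesday's | 0.010 M | 0.0120 M | 3.00 mM | 20 d |
| Monday's | 0.010 M | 0.0200 M | 3.00 mM | 20 d |

    first end groups + second end groups → links (k1 = 45.3 /M/h)
    first end groups + second end groups → rings, rate k2*[first end groups] as long as [second end groups] is above zero (k2 = 0.184 /h)
    second end groups + protic impurity → quenched reagent (k3 = 4.49 /M/h)
    second end groups + links → over-reaction product (k4 = 11.0 /M/h)

- share of links in all that became links or rings or over-reaction product for Friday's, Wednesday's, Monday's, in this order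
- how the row runs (falls, then rises / rises all the way / rises, then falls / hardly changes / falls all the way)

- "hardly changes" means that all values lie within two and a half points (for a concentration: within two and a half percent of the largest)
- run time (Friday's): 20 d

Each first end group that reacts takes one second end group, whether it ends as a link or as a ring. So the quantity to carry is the surplus: charged [second end groups] minus charged [first end groups]. It is −0.00400 M on Friday's, 0.00200 M on Wednesday's and 0.0100 M on Monday's. Friday's flask has second end groups as the limiting reagent, since its charge is smaller than that of first end groups.

A surplus has two ways out, onto links or onto the protic impurity. Now turn the constants into times. At the charged impurity, Friday's half-life of second end groups by that step alone is 2.1 d. With links taken at the charge of first end groups, the half-life against links is shorter, 0.263 d. On Friday's, at the charged amounts, the half-life of first end groups by the link-forming step alone (0.11 d) and that of links by over-reaction alone (0.44 d) are also shorter than the 20 d of the run.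

I therefore expect more of the surplus to go onto links than onto the protic impurity; that surplus is 20.0% of the first end groups charged on Wednesday's and 100% on Monday's. Meanwhile the starting ratio of rings to links falls from 0.68 on Friday's to 0.338 on Wednesday's. My reckoning gives a rise and then a drop, but no row of numbers.

The forecast gives 36%, 43% and 2%, a row that rises, then falls, on the ground that at large excess “the share collapses to a few percent”.

The simulation gives 37.0%, 41.2% and 1.67%, a row that rises, then falls. After 20.0 d, Monday's flask holds links at 1.67% of the first end groups charged, against 74.9% as over-reaction product. Monday's surplus of 0.0100 M is found there as 0.00749 M in over-reaction product, 0.00242 M in quenched reagent and 8.87 × 10⁻⁵ M still as second end groups. Wednesday's surplus of 0.00200 M stands after 20.0 d as 0.00152 M in over-reaction product and 4.78 × 10⁻⁴ M in quenched reagent.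

The numbers of this flask were drawn at random within sensible limits; the flask was simulated.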